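**Plan**
- Retrosynthetic cuts, in order: the two O-benzyl groups; the C1=C2 alkene (back to a C1 carbinol and a dithiane-masked aroyl ketone); the C1–C8a aryl bond; then C3–C4 and C2–C(aroyl) together.
- Enabling feature: C1 (vinylic CH, aldehyde oxidation level), C2, C3 and the CH2OH carbon (carboxyl level) are the four carbons of a 5-alkoxyfuran-2(5H)-one. Its two alkene carbons become C2 and C3 and take up the aroyl carbon and the C4 benzyl group that carries ring A.
- Forward: the chain is assembled in one flask (dithiane anion adds to the butenolide, the enolate is benzylated). The only new ring (C1–C4, C4a, C8a) is then closed by attack of ring A on the acetal carbon, giving a bridged lactone. Reduction, ketone unmasking, dehydration and debenzylation follow.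
- Stereochemistry: (−)-menthol is the only source. Its crystalline (5R) acetal directs the conjugate addition to the opposite face, the new C2 substituent directs the benzylation trans, and this C3 centre (R) is the one kept. The C1 and C2 centres are removed by the dehydration.

Key step: step 6

Remark: atom labels C1–C4, C4a–C8a and ring A refer to the dihydronaphthalene of the target (C1 vinylic CH, C2 aroyl-bearing carbon, C3 the stereocentre, C4 the benzylic CH2). 4-Benzyloxy-3-methoxybenzaldehyde (O-benzylvanillin) is taken as a purchased compound.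

**Step 1**
Reactants: 1 furfural
Product: 3 5-hydroxyfuran-2(5H)-one (racemic lactol), via furfural endoperoxide 2 (not isolated)
Conditions: O2, hν (visible light), methylene blue (3,7-bis(dimethylamino)phenothiazin-5-ium chloride, C16H18ClN3S, catalytic), MeOH, 20 °C
Reagents that add atoms: dioxygen, O=O
Why: Sensitised singlet-oxygen [4+2] cycloaddition to the furan gives endoperoxide 2, whose formyl group is attacked by methanol and expelled as methyl formate in a Baeyer–Villiger-like fragmentation that leaves the γ-hydroxybutenolide (furan photooxygenation); the lactol centre formed is racemic and is settled only in step 2.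

**Step 2**
Reactants: 3 5-hydroxyfuran-2(5H)-one; 4 (−)-menthol
Product: 5 (5R)-5-[(1R,2S,5R)-menthyloxy]furan-2(5H)-one
Conditions: 4-MeC6H4SO3H·H2O (catalytic), toluene, reflux with azeotropic removal of water; crystallisation from hexane at −20 °C, mother liquor re-equilibrated with the acid and recrystallised
Reagents that add atoms: none
Why: Acid-catalysed acetalisation of the lactol with the chiral alcohol gives both C5 epimers, which interconvert through the oxocarbenium ion, so selective crystallisation of the (5R) diastereomer (crystallisation-induced diastereomer enrichment under control of the menthyl group) should deliver a single stereoisomer.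

**Step 3**
Reactants: 6 4-benzyloxy-3-methoxybenzaldehyde; 7 propane-1,3-dithiol
Product: 8 2-(4-benzyloxy-3-methoxyphenyl)-1,3-dithiane
Conditions: BF3·OEt2 (catalytic), CH2Cl2, 0 °C → rt
Reagents that add atoms: none
Why: Lewis-acid-catalysed dithioacetalisation of an aromatic aldehyde is routine, and the aryl benzyl ether tolerates catalytic BF3·OEt2.

**Step 4**
Reactants: 6 4-benzyloxy-3-methoxybenzaldehyde
Product: 9 (4-benzyloxy-3-methoxyphenyl)methanol
Conditions: NaBH4, MeOH/THF, 0 °C
Reagents that add atoms: none
Why: Hydride reduction of an aldehyde to the primary alcohol (NaBH4 reduction) is reliable and touches nothing else in the molecule.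

**Step 5**
Reactants: 9 (4-benzyloxy-3-methoxyphenyl)methanol
Product: 10 4-benzyloxy-3-methoxybenzyl bromide
Conditions: PBr3, Et2O, 0 °C; used freshly prepared
Reagents that add atoms: phosphorus tribromide, BrP(Br)Br
Why: Conversion of a benzylic alcohol into the bromide through its phosphite ester (PBr3 bromination, nucleophilic substitution) is standard for electron-rich benzyl alcohols, and the labile bromide is used at once.

**Step 6**
Reactants: 8 2-(4-benzyloxy-3-methoxyphenyl)-1,3-dithiane; 5 (5R)-5-[(1R,2S,5R)-menthyloxy]furan-2(5H)-one; 10 4-benzyloxy-3-methoxybenzyl bromide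
Product: 13 (3R,4R,5R)-3-(4-benzyloxy-3-methoxybenzyl)-4-[2-(4-benzyloxy-3-methoxyphenyl)-1,3-dithian-2-yl]-5-[(1R,2S,5R)-menthyloxy]dihydrofuran-2(3H)-one (3,4-trans, 4,5-trans), via 2-lithio-2-(4-benzyloxy-3-methoxyphenyl)-1,3-dithiane 11 (not isolated), via lithium enolate of the 1,4-adduct 12 (not isolated)
Conditions: 8, n-BuLi, THF, −78 → −20 °C; 5, −78 °C; 10, DMPU, −78 → −20 °C; aq. NH4Cl
Reagents that add atoms: none
Why: n-BuLi deprotonates dithiane 8 to the sulfur-stabilised carbanion 11, which adds in a Michael fashion to C4 of butenolide 5 (the future C2) and forms the bond to the masked aroyl carbon; the resulting lithium enolate 12 is then C-benzylated by bromide 10 in an SN2 step that forms the future C3–C4 bond. The closest known reaction type is the tandem conjugate addition–enolate alkylation of lithiated aryl dithioacetals on 5-alkoxyfuran-2(5H)-ones, the usual entry to trans-dibenzylbutyrolactone lignans. No ring is closed; two skeletal bonds and two stereocentres are made on the intact lactone ring. The lactone C4 centre is controlled by the C5 acetal centre, since the menthyloxy group blocks its own face and the carbanion enters anti to it, and the lactone C3 centre (C3 of the target) is controlled by the new bulky dithianyl group at C4, the bromide again entering anti, so the 3,4-trans-4,5-trans lactone should result. The step needs 1,4- over 1,2-addition, secured by the soft, delocalised and hindered dithianyl anion at low temperature, and two facial selectivities, secured by the flat five-membered ring carrying first the C5 and then the C4 substituent. DMPU is added with the bromide so that C-alkylation outruns proton transfer and retro-Michael loss of the dithiane.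

**Step 7**
Reactants: 13 the all-trans lactone acetal
Product: 14 (1R,2R,3R)-7-benzyloxy-2-[2-(4-benzyloxy-3-methoxyphenyl)-1,3-dithian-2-yl]-1-hydroxy-6-methoxy-1,2,3,4-tetrahydronaphthalene-3-carboxylic acid 1,3-lactone (bridged γ-lactone from the C1 oxygen to the C3 carboxyl; benzo-fused 6-oxabicyclo[3.2.1]octan-7-one)
Conditions: Me3SiOSO2CF3 (0.2 equiv), CH2Cl2, −40 → 0 °C; aq. NaHCO3
Reagents that add atoms: none
Why: Lewis-acid ionisation of the lactol acetal releases menthol and an acyloxocarbenium ion at C1 that is attacked by ring A at its position para to the methoxy group (intramolecular Friedel–Crafts alkylation, 6-exo-trig with respect to the C=O+ bond), which closes the carbocycle cis across the lactone and so gives the 1,3-bridged lactone, the new C1 centre being fixed by the tether while C3 is untouched.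

**Step 8**
Reactants: 14 the bridged lactone
Product: 15 (1R,2R,3R)-7-benzyloxy-2-[2-(4-benzyloxy-3-methoxyphenyl)-1,3-dithian-2-yl]-3-(hydroxymethyl)-6-methoxy-1,2,3,4-tetrahydronaphthalen-1-ol (1,2,3-all-cis)
Conditions: LiAlH4, THF, 0 °C → rt; H2O, aq. NaOH
Reagents that add atoms: none
Why: LiAlH4 reduction of a lactone to the diol turns the carboxyl carbon into the CH2OH group at C3 and leaves C1 as a benzylic alcohol, while the dithiane and the benzyl ethers are inert to hydride and no stereocentre is touched.

**Step 9**
Reactants: 15 the dithiane diol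
Product: 16 [(1R,2R,3R)-7-benzyloxy-1-hydroxy-3-(hydroxymethyl)-6-methoxy-1,2,3,4-tetrahydronaphthalen-2-yl](4-benzyloxy-3-methoxyphenyl)methanone
Conditions: HgCl2, CaCO3, MeCN/H2O (4:1), rt
Reagents that add atoms: water, O
Why: Thiophilic metal-assisted hydrolysis of the dithioacetal (dithiane unmasking, the closing half of the Corey–Seebach umpolung) should free the aryl ketone under buffered conditions that spare the benzylic alcohol.

**Step 10**
Reactants: 16 the β-hydroxy ketone
Product: 17 [(3R)-7-benzyloxy-3-(hydroxymethyl)-6-methoxy-3,4-dihydronaphthalen-2-yl](4-benzyloxy-3-methoxyphenyl)methanone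
Conditions: 4-MeC6H4SO3H·H2O (0.2 equiv), THF/H2O (10:1), 40 °C, under argon
Reagents that add atoms: none
Why: Acid-catalysed dehydration of a β-hydroxy ketone (aldol-type E1 elimination) is helped here by the C1 cation being benzylic and para to the C6 methoxy group, and the doubly conjugated C1=C2 enone is the thermodynamic sink to which any reversible trapping of that cation by the hydroxyl groups returns in the aqueous medium, C3 not being involved.

**Step 11**
Reactants: 17 the enone bis(benzyl ether)
Product: 18 [(3R)-7-hydroxy-3-(hydroxymethyl)-6-methoxy-3,4-dihydronaphthalen-2-yl](4-hydroxy-3-methoxyphenyl)methanone (CNP0352298.1)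
Conditions: BCl3 (1 M in CH2Cl2), C6HMe5 (pentamethylbenzene), CH2Cl2, −78 °C; MeOH, then H2O
Reagents that add atoms: none
Why: Boron trichloride with pentamethylbenzene as a non-basic benzyl cation scavenger cleaves aryl benzyl ethers at low temperature (Lewis-acid debenzylation) without reducing the C1=C2 alkene or cleaving the aryl methyl ethers.

**Compound list**
1 | furfural | O=Cc1ccco1 | starting material
2 | furfural endoperoxide, 2,3,7-trioxabicyclo[2.2.1]hept-5-ene-1-carbaldehyde (racemic) | O=CC12C=CC(OO1)O2 | intermediate (not isolated)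
3 | 5-hydroxyfuran-2(5H)-one (racemic) | O=C1C=CC(O)O1 | intermediate
4 | (−)-menthol, (1R,2S,5R)-2-isopropyl-5-methylcyclohexan-1-ol | CC(C)[C@@H]1CC[C@@H](C)C[C@H]1O | starting material
5 | (5R)-5-[(1R,2S,5R)-menthyloxy]furan-2(5H)-one | O=C1C=C[C@H](O[C@@H]2C[C@H](C)CC[C@H]2C(C)C)O1 | intermediate
6 | 4-benzyloxy-3-methoxybenzaldehyde | COc1cc(C=O)ccc1OCc1ccccc1 | starting material
7 | propane-1,3-dithiol | SCCCS | starting material
8 | 2-(4-benzyloxy-3-methoxyphenyl)-1,3-dithiane | COc1cc(C2SCCCS2)ccc1OCc1ccccc1 | intermediate
9 | (4-benzyloxy-3-methoxyphenyl)methanol | COc1cc(CO)ccc1OCc1ccccc1 | intermediate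
10 | 4-benzyloxy-3-methoxybenzyl bromide | COc1cc(CBr)ccc1OCc1ccccc1 | intermediate
11 | 2-lithio-2-(4-benzyloxy-3-methoxyphenyl)-1,3-dithiane | [Li]C1(c2ccc(OCc3ccccc3)c(OC)c2)SCCCS1 | intermediate (not isolated)
12 | lithium enolate of (4R,5R)-4-[2-(4-benzyloxy-3-methoxyphenyl)-1,3-dithian-2-yl]-5-[(1R,2S,5R)-menthyloxy]dihydrofuran-2(3H)-one | [Li]OC1=C[C@@H](C2(c3ccc(OCc4ccccc4)c(OC)c3)SCCCS2)[C@H](O[C@@H]2C[C@H](C)CC[C@H]2C(C)C)O1 | intermediate (not isolated)
13 | (3R,4R,5R)-3-(4-benzyloxy-3-methoxybenzyl)-4-[2-(4-benzyloxy-3-methoxyphenyl)-1,3-dithian-2-yl]-5-[(1R,2S,5R)-menthyloxy]dihydrofuran-2(3H)-one | O=C1O[C@@H](O[C@@H]2C[C@H](C)CC[C@H]2C(C)C)[C@H](C2(c3ccc(OCc4ccccc4)c(OC)c3)SCCCS2)[C@H]1Cc1ccc(OCc2ccccc2)c(OC)c1 | intermediate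
14 | (1R,2R,3R)-7-benzyloxy-2-[2-(4-benzyloxy-3-methoxyphenyl)-1,3-dithian-2-yl]-1-hydroxy-6-methoxy-1,2,3,4-tetrahydronaphthalene-3-carboxylic acid 1,3-lactone | O=C1O[C@H]2c3cc(OCc4ccccc4)c(OC)cc3C[C@@H]1[C@H]2C1(c2ccc(OCc3ccccc3)c(OC)c2)SCCCS1 | intermediate
15 | (1R,2R,3R)-7-benzyloxy-2-[2-(4-benzyloxy-3-methoxyphenyl)-1,3-dithian-2-yl]-3-(hydroxymethyl)-6-methoxy-1,2,3,4-tetrahydronaphthalen-1-ol | O[C@H]1c2cc(OCc3ccccc3)c(OC)cc2C[C@@H](CO)[C@H]1C1(c2ccc(OCc3ccccc3)c(OC)c2)SCCCS1 | intermediate
16 | [(1R,2R,3R)-7-benzyloxy-1-hydroxy-3-(hydroxymethyl)-6-methoxy-1,2,3,4-tetrahydronaphthalen-2-yl](4-benzyloxy-3-methoxyphenyl)methanone | O[C@H]1c2cc(OCc3ccccc3)c(OC)cc2C[C@@H](CO)[C@H]1C(=O)c1ccc(OCc2ccccc2)c(OC)c1 | intermediate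
17 | [(3R)-7-benzyloxy-3-(hydroxymethyl)-6-methoxy-3,4-dihydronaphthalen-2-yl](4-benzyloxy-3-methoxyphenyl)methanone | COc1cc(C(=O)C2=Cc3cc(OCc4ccccc4)c(OC)cc3C[C@H]2CO)ccc1OCc1ccccc1 | intermediate
18 | [(3R)-7-hydroxy-3-(hydroxymethyl)-6-methoxy-3,4-dihydronaphthalen-2-yl](4-hydroxy-3-methoxyphenyl)methanone | COc1cc(C(=O)C2=Cc3cc(O)c(OC)cc3C[C@H]2CO)ccc1O | target

**Step count**
Total: 11 steps. Longest linear sequence: 8 steps (1 → 3 → 5 → 13 → 14 → 15 → 16 → 17 → 18; the branch 6 → 9 → 10 → 13 → 18 is equally long).

**Steps most likely to fail**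

Step 7 (ring closure). The hindered menthyl acetal may ionise only sluggishly. Stronger acid would then be needed, and under it the benzyl ethers could be lost, the cation could fragment with loss of the dithianyl group, or it could eliminate towards a butenolide and erase C3. The fallback changes the leaving group. Setting out from 13, the menthyl acetal would be hydrolysed with aqueous acid (CF3CO2H/H2O/THF, 40 °C) to the 5-hydroxy lactone F1, the closed form of the C1 aldehyde acid. Acetylation (Ac2O, pyridine) would give the 5-acetoxy lactone F2. Its acetate should ionise with BF3·OEt2 in CH2Cl2 at −78 °C, mild enough for the benzyl ethers and the dithiane, and the same Friedel–Crafts closure comes back to the route at 14.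

Step 6 (three-component coupling). Alkylation of enolate 12 may be slower than proton transfer or retro-Michael reversal, and the electron-rich bromide may be consumed by self-condensation. The fallback separates the two bond formations. From 8 (lithiated as in step 6) and 5, the conjugate addition alone would be run and quenched with aq. NH4Cl to isolate the trans mono-adduct (4R,5R)-4-[2-(4-benzyloxy-3-methoxyphenyl)-1,3-dithian-2-yl]-5-[(1R,2S,5R)-menthyloxy]dihydrofuran-2(3H)-one F3. Its enolate 12 would then be regenerated with LiN(i-Pr)2 in THF/DMPU at −78 °C and alkylated with 10, coming back to the route at 13.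

Step 11 (debenzylation). BCl3 may over-react: cleavage of the guaiacyl methyl ethers, addition of HCl to the enone, or ionisation at the primary alcohol. The fallback removes the benzyl groups before the alkene exists. From 16, hydrogenolysis (H2, Pd/C, EtOAc, rt) would give the bis-phenol β-hydroxy ketone F4. The aqueous-acid dehydration of step 10 applied to it would then lead directly to 18, bypassing 17.

**Further compounds**
F1 | step 7 | (3R,4R)-3-(4-benzyloxy-3-methoxybenzyl)-4-[2-(4-benzyloxy-3-methoxyphenyl)-1,3-dithian-2-yl]-5-hydroxydihydrofuran-2(3H)-one (C5 epimers) | O=C1OC(O)[C@H](C2(c3ccc(OCc4ccccc4)c(OC)c3)SCCCS2)[C@H]1Cc1ccc(OCc2ccccc2)c(OC)c1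
F2 | step 7 | (3R,4R)-5-acetoxy-3-(4-benzyloxy-3-methoxybenzyl)-4-[2-(4-benzyloxy-3-methoxyphenyl)-1,3-dithian-2-yl]dihydrofuran-2(3H)-one (C5 epimers) | O=C1OC(OC(C)=O)[C@H](C2(c3ccc(OCc4ccccc4)c(OC)c3)SCCCS2)[C@H]1Cc1ccc(OCc2ccccc2)c(OC)c1
F3 | step 6 | (4R,5R)-4-[2-(4-benzyloxy-3-methoxyphenyl)-1,3-dithian-2-yl]-5-[(1R,2S,5R)-menthyloxy]dihydrofuran-2(3H)-one | O=C1C[C@@H](C2(c3ccc(OCc4ccccc4)c(OC)c3)SCCCS2)[C@H](O[C@@H]2C[C@H](C)CC[C@H]2C(C)C)O1
F4 | step 11 | [(1R,2R,3R)-1,7-dihydroxy-3-(hydroxymethyl)-6-methoxy-1,2,3,4-tetrahydronaphthalen-2-yl](4-hydroxy-3-methoxyphenyl)methanone | O[C@H]1c2cc(O)c(OC)cc2C[C@@H](CO)[C@H]1C(=O)c1ccc(O)c(OC)c1
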